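**Retrosynthetic overview**

1. Target ⇐ (10R)-10,11-epoxide (aluminium-amide isomerisation to the isopropenyl carbinol) ⇐ prenyl alkene (Shi epoxidation, sets C10).
2. The only ring ⇐ acyclic (2S,3S,6Z)-2-bromo-3-chlorofarnesyl triflate by the bisabolane-type C1–C6 cation–olefin closure: the 6,7-alkene is the π-nucleophile and the C7 cation is trapped by formate. The C1 electrophile is the C1–C2 bromonium ion, so the halogens go on before the ring closes (Br–Cl addition to a finished cyclohexene would give the trans-diaxial C2/C3 epimers).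
3. Bromochlorohydrin ⇐ (2Z,6Z)-farnesol by catalytic enantioselective anti bromochlorination of the allylic alkene (sets C2 and C3; 2Z gives trans Br/Cl in the ring; 6Z plus anti addition gives 6S,7R).
4. (2Z,6Z)-Farnesol ⇐ neryl bromide + dilithiated prenol, from nerol and prenol.
5. Ring order: a single carbocycle, formed in step 4 of 6.

Assumption and numbering: isomerically pure (2Z,6Z)-farnesol is taken as too costly to buy and is made from nerol and prenol. Positions use farnesane numbering (C1 ring CH2 next to CHBr, C2 CHBr, C3 CCl(Me), C6 ring CH bearing the side chain, C7 C(OH)Me, C10 CHOH, C11 isopropenyl carbon). The target is (3R,6R)-6-[(1S,3S,4S)-3-bromo-4-chloro-4-methylcyclohexyl]-2-methylhept-1-ene-3,6-diol, with Br and Cl trans-diequatorial and Br cis to the side chain.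

**Route**

Step 1
Reactants: 1 nerol, (2Z)-3,7-dimethylocta-2,6-dien-1-ol
Product: 2 neryl bromide, (2Z)-1-bromo-3,7-dimethylocta-2,6-diene
Conditions: PBr3 (0.4 equiv), Et2O, −10 °C
Reagents that add atoms: phosphorus tribromide, BrP(Br)Br
Why: PBr3 bromination of a primary allylic alcohol (SN2 of bromide on the phosphite ester) is fast at −10 °C, leaves the 2Z and the distal alkene untouched, and creates no stereocentre.

Step 2
Reactants: 3 prenol, 3-methylbut-2-en-1-ol; 2 neryl bromide
Product: 5 (2Z,6Z)-3,7,11-trimethyldodeca-2,6,10-trien-1-ol [(2Z,6Z)-farnesol], via dilithiated prenol 4 (not isolated)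
Conditions: n-BuLi (2.1 equiv), TMEDA, Et2O–hexane, 0 °C → rt (on 3); then 2, −78 → 0 °C; H2O
Reagents that add atoms: none
Why: Alkoxide-directed allylic lithiation removes a proton from the methyl group cis to CH2OLi and the chelated (Z)-dianion is alkylated at its CH2 terminus by the primary allylic bromide (SN2 dianion alkylation), so the new 2,3-alkene is Z, the neryl alkene stays Z, and no stereocentre is formed.

Step 3
Reactants: 5 (2Z,6Z)-farnesol
Product: 6 (2S,3S,6Z)-2-bromo-3-chloro-3,7,11-trimethyldodeca-6,10-dien-1-ol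
Conditions: NBS (1.1 equiv), ClTi(OiPr)3 (1.1 equiv), Schiff-base ligand 2,4-di-tert-butyl-6-[(E)-{[1-hydroxy-3,3-dimethyl-1,1-diphenylbutan-2-yl]imino}methyl]phenol (20 mol %, the antipode that gives 2S,3S), hexanes, −20 °C
Reagents that add atoms: N-bromosuccinimide, O=C1CCC(=O)N1Br; chlorotitanium triisopropoxide, CC(C)O[Ti](Cl)(OC(C)C)OC(C)C
Why: Titanium/Schiff-base-catalysed enantioselective bromochlorination of an allylic alcohol (Burns type): the substrate is bound to Ti as its alkoxide so that only the 2,3-alkene is attacked by Br+, chloride is delivered from Ti to the tertiary C3 anti to the bromonium bridge, the 2Z geometry therefore gives the like pair and the chosen ligand antipode gives 2S,3S (C2 and C3 are set here, the 6,7- and 10,11-alkenes are spectators).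

Step 4
Reactants: 6 (2S,3S,6Z)-2-bromo-3-chloro-3,7,11-trimethyldodeca-6,10-dien-1-ol
Product: 9 (2R)-2-[(1S,3S,4S)-3-bromo-4-chloro-4-methylcyclohexyl]-6-methylhept-5-en-2-ol, via primary triflate 7 (not isolated), via tertiary formate 8 (not isolated)
Conditions: Tf2O (1.05 equiv), 2,6-di-tert-butyl-4-methylpyridine (2.5 equiv), CH2Cl2, −78 °C; then into HCO2H–CH2Cl2 (1:1), −20 → 0 °C; crude + K2CO3 (cat.), MeOH, 0 °C
Reagents that add atoms: formic acid, O=CO
Why: Proposed new method: cation–olefin (π-) cyclisation in which the β-bromo primary triflate can ionise only with anchimeric assistance by the C2 bromine, giving a configurationally defined C1–C2 bromonium ion that the 6,7-alkene opens at the unhindered primary C1 (C2 is neopentylic and deactivated by the β-chlorine) through a chair in which Br must be equatorial (anti to the forming C1–C6 bond) and the alkene arm is equatorial, which sets C6 as S, while formic acid captures the developing C7 cation anti to the new C–C bond so that the 6Z geometry gives 7R, and mild methanolysis then frees the tertiary alcohol; the closest known reaction types are the formic acid cyclisation of nerolidol or farnesol to bisabolyl formate by anti addition across the 6,7-alkene, π-participation in sulfonate formolysis, and enantiospecific bromonium generation from β-bromo alcohol derivatives with intramolecular alkene capture.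

Step 5
Reactants: 9 (2R)-2-[(1S,3S,4S)-3-bromo-4-chloro-4-methylcyclohexyl]-6-methylhept-5-en-2-ol
Product: 10 (2R)-2-[(1S,3S,4S)-3-bromo-4-chloro-4-methylcyclohexyl]-4-[(2R)-3,3-dimethyloxiran-2-yl]butan-2-ol
Conditions: 1,2:4,5-di-O-isopropylidene-β-D-erythro-2,3-hexodiulo-2,6-pyranose (D-fructose-derived Shi ketone, 0.3 equiv), KHSO5 (as 2KHSO5·KHSO4·K2SO4), K2CO3, Bu4NHSO4, MeCN–CH2(OMe)2–aq. Na2B4O7 buffer (pH 10.5), 0 °C
Reagents that add atoms: potassium peroxymonosulfate, [K+].[O-]S(=O)(=O)OO
Why: Shi asymmetric epoxidation: the chiral dioxirane attacks the only alkene, the trisubstituted prenyl double bond, through the spiro transition state that gives the (R)-epoxide and thus sets C10, while the tertiary alcohol, the secondary bromide and the tertiary chloride are inert at pH 10.5 and 0 °C.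

Step 6
Reactants: 10 (2R)-2-[(1S,3S,4S)-3-bromo-4-chloro-4-methylcyclohexyl]-4-[(2R)-3,3-dimethyloxiran-2-yl]butan-2-ol
Product: 11 (3R,6R)-6-[(1S,3S,4S)-3-bromo-4-chloro-4-methylcyclohexyl]-2-methylhept-1-ene-3,6-diol (CNP0226035.2)
Conditions: Et2AlCl + lithium 2,2,6,6-tetramethylpiperidide (gives Et2Al–TMP, 4 equiv), toluene, 0 °C → rt; aq. potassium sodium tartrate
Reagents that add atoms: none
Why: Aluminium-amide epoxide-to-allylic-alcohol isomerisation (Yamamoto type): after the first equivalent has capped the C7 hydroxyl as its aluminium alkoxide, Al binds the epoxide oxygen and the piperidide nitrogen removes a proton from a C11 methyl group in a cyclic syn transition state with cleavage of the tertiary C–O bond, so the C10–O bond and its R configuration are kept and the isopropenyl group appears, while the equatorial Br and Cl have no antiperiplanar ring hydrogen for E2.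

**Compound list**

1 | nerol, (2Z)-3,7-dimethylocta-2,6-dien-1-ol | CC(C)=CCC/C(C)=C\CO | starting material
2 | neryl bromide, (2Z)-1-bromo-3,7-dimethylocta-2,6-diene | CC(C)=CCC/C(C)=C\CBr | intermediate
3 | prenol, 3-methylbut-2-en-1-ol | CC(C)=CCO | starting material
4 | dilithiated prenol, lithium (2Z)-4-lithio-3-methylbut-2-en-1-olate | [Li]C/C(C)=C\CO[Li] | intermediate
5 | (2Z,6Z)-farnesol, (2Z,6Z)-3,7,11-trimethyldodeca-2,6,10-trien-1-ol | CC(C)=CCC/C(C)=C\CC/C(C)=C\CO | intermediate
6 | (2S,3S,6Z)-2-bromo-3-chloro-3,7,11-trimethyldodeca-6,10-dien-1-ol | CC(C)=CCC/C(C)=C\CC[C@](C)(Cl)[C@@H](Br)CO | intermediate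
7 | (2S,3S,6Z)-2-bromo-3-chloro-3,7,11-trimethyldodeca-6,10-dien-1-yl trifluoromethanesulfonate | CC(C)=CCC/C(C)=C\CC[C@](C)(Cl)[C@@H](Br)COS(=O)(=O)C(F)(F)F | intermediate
8 | (2R)-2-[(1S,3S,4S)-3-bromo-4-chloro-4-methylcyclohexyl]-6-methylhept-5-en-2-yl formate | CC(C)=CCC[C@@](C)(OC=O)[C@H]1CC[C@](C)(Cl)[C@@H](Br)C1 | intermediate
9 | (2R)-2-[(1S,3S,4S)-3-bromo-4-chloro-4-methylcyclohexyl]-6-methylhept-5-en-2-ol | CC(C)=CCC[C@@](C)(O)[C@H]1CC[C@](C)(Cl)[C@@H](Br)C1 | intermediate
10 | (2R)-2-[(1S,3S,4S)-3-bromo-4-chloro-4-methylcyclohexyl]-4-[(2R)-3,3-dimethyloxiran-2-yl]butan-2-ol | CC1(C)O[C@@H]1CC[C@@](C)(O)[C@H]2CC[C@](C)(Cl)[C@@H](Br)C2 | intermediate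
11 | (3R,6R)-6-[(1S,3S,4S)-3-bromo-4-chloro-4-methylcyclohexyl]-2-methylhept-1-ene-3,6-diol | C=C(C)[C@H](O)CC[C@@](C)(O)[C@H]1CC[C@](C)(Cl)[C@@H](Br)C1 | target

**Step count**

Total steps: 6. Longest linear sequence: 6 steps (1 → 11); prenol 3 enters in step 2.

**Three steps most likely to fail**

Step 4 (ring closure). There is no direct precedent for six-ring closure by an alkene on the primary carbon of a bromonium ion. The competing paths are attack at C2 (five-membered ring), formolysis at C1 (which returns 6 after methanolysis), E1 loss from the C7 cation, leakage of the anti capture (C7 epimer) and the axial-arm chair (C6 epimer). The fallback sets out from 6 and comes back at 9. It changes how the cation is made, from sulfonate solvolysis in a nucleophilic acid to halophile-triggered ionisation with water as the terminating nucleophile. Iodination of 6 (I2, PPh3, imidazole, CH2Cl2, 0 °C) gives (2R,3S,6Z)-2-bromo-3-chloro-1-iodo-3,7,11-trimethyldodeca-6,10-diene F1 (same spatial arrangement as 6; the C2 descriptor changes only by priority). AgBF4 with 2,6-di-tert-butylpyridine in HFIP–H2O at −20 °C then abstracts iodide with bromine participation, the same bromonium ion cyclises, and water adds at C7 to give 9 directly.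

Step 6 (epoxide to allylic alcohol). The aluminium amide may cause E2 or ionisation at the tertiary chloride, and the γ-hydroxy epoxide 10 may close to a tetrahydrofuran. The fallback sets out from 9, leaves 10 out, and comes back at 11. A Schenck ene reaction (O2, tetraphenylporphyrin, hν, CH2Cl2, 0 °C) followed by PPh3 in the same flask gives, through the secondary hydroperoxides (6R)-6-[(1S,3S,4S)-3-bromo-4-chloro-4-methylcyclohexyl]-3-hydroperoxy-2-methylhept-1-en-6-ol F2, the C3-epimeric allylic alcohols (6R)-6-[(1S,3S,4S)-3-bromo-4-chloro-4-methylcyclohexyl]-2-methylhept-1-ene-3,6-diol F3. The regioisomeric tertiary allylic alcohol (3E,6R)-6-[(1S,3S,4S)-3-bromo-4-chloro-4-methylcyclohexyl]-2-methylhept-3-ene-2,6-diol F4 forms alongside. Dess–Martin periodinane oxidises only the secondary alcohol, giving (6R)-6-[(1S,3S,4S)-3-bromo-4-chloro-4-methylcyclohexyl]-6-hydroxy-2-methylhept-1-en-3-one F5, which is separated from unchanged F4. Corey–Bakshi–Shibata reduction of F5 with (S)-2-methyl-CBS-oxazaborolidine and catecholborane (toluene, −78 °C; isopropenyl as the large group) gives 11.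

Step 2 (dianion alkylation). The allyl dianion can react at its internal carbon, neryl bromide can react SN2′, and yields of such couplings are moderate. The fallback sets out from 2 and comes back at 5. It changes the nucleophile to a carboxylate dienolate: the copper dienolate of 3-methylbut-2-enoic acid (2 LDA, then CuI, THF, −78 °C) is alkylated at its γ-carbon by 2, mainly with 2Z geometry, to give (2Z,6Z)-3,7,11-trimethyldodeca-2,6,10-trienoic acid F6. F6 is freed from its 2E isomer and reduced with LiAlH4 (Et2O, 0 °C) to 5.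

**Further compounds**

F1 | step 4 | (2R,3S,6Z)-2-bromo-3-chloro-1-iodo-3,7,11-trimethyldodeca-6,10-diene | CC(C)=CCC/C(C)=C\CC[C@](C)(Cl)[C@@H](Br)CI
F2 | step 6 | (6R)-6-[(1S,3S,4S)-3-bromo-4-chloro-4-methylcyclohexyl]-3-hydroperoxy-2-methylhept-1-en-6-ol (both C3 epimers) | C=C(C)C(OO)CC[C@@](C)(O)[C@H]1CC[C@](C)(Cl)[C@@H](Br)C1
F3 | step 6 | (6R)-6-[(1S,3S,4S)-3-bromo-4-chloro-4-methylcyclohexyl]-2-methylhept-1-ene-3,6-diol (both C3 epimers) | C=C(C)C(O)CC[C@@](C)(O)[C@H]1CC[C@](C)(Cl)[C@@H](Br)C1
F4 | step 6 | (3E,6R)-6-[(1S,3S,4S)-3-bromo-4-chloro-4-methylcyclohexyl]-2-methylhept-3-ene-2,6-diol | CC(C)(O)/C=C/C[C@@](C)(O)[C@H]1CC[C@](C)(Cl)[C@@H](Br)C1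
F5 | step 6 | (6R)-6-[(1S,3S,4S)-3-bromo-4-chloro-4-methylcyclohexyl]-6-hydroxy-2-methylhept-1-en-3-one | C=C(C)C(=O)CC[C@@](C)(O)[C@H]1CC[C@](C)(Cl)[C@@H](Br)C1
F6 | step 2 | (2Z,6Z)-3,7,11-trimethyldodeca-2,6,10-trienoic acid | CC(C)=CCC/C(C)=C\CC/C(C)=C\C(=O)O
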